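**Retrosynthetic overview** (ring A = 3-hydroxyphenyl, ring B = para-phenylene, ring C = phenol ring carrying the ether, ring D = catechol ring)
1. Target ⇒ one-pot hydrogenation and debenzylation of a tetra-O-benzyl bis-stilbene.
2. C–D ethene bond ⇒ ring C aldehyde (acceptor) + ring D aldehyde used as its N–H hydrazone, a benzyl-carbanion equivalent, so two aldehyde carbons are joined.
3. B–O–C diaryl ether ⇒ copper-catalysed coupling of an A–B bromostilbene with 4-(benzyloxy)-3-hydroxybenzaldehyde.
4. A–B ethene bond ⇒ the same hydrazone coupling between 3-(benzyloxy)benzaldehyde (donor) and 4-bromobenzaldehyde (acceptor).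
5. No ring is built: rings A, B, C and D are all bought as benzaldehydes and joined in the order A–B, then B–O–C, then C–D.

Assumption: the target has no stereocentre and no stereogenic double bond, so it is achiral and needs no enantiocontrol; the three benzyl-protected benzaldehydes are taken as catalogue starting materials.

**Step 1**
Reactants: 1 3-(benzyloxy)benzaldehyde; 2 4-bromobenzaldehyde
Product: 4 1-(benzyloxy)-3-[(E)-2-(4-bromophenyl)ethenyl]benzene, via hydrazone 3 (not isolated)
Conditions: 1 (1.2 equiv), N2H4·H2O (1.25 equiv), THF, rt, 30 min; then 2 (1.0 equiv), [Ru(p-cymene)Cl2]2 (1.5 mol%), Me2PCH2CH2PMe2 (dmpe, 3 mol%), KOt-Bu (50 mol%), THF, 80 °C, 12 h, argon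
Reagents that add atoms: hydrazine hydrate, NN.O (its two nitrogens are held in 3 and leave as N2 before 4)
Why: Ruthenium-catalysed, hydrazine-mediated reductive carbonyl cross-coupling (carbonyl umpolung), in which hydrazone 3 bound to divalent ruthenium acts as a benzyl-carbanion equivalent that adds through its former carbonyl carbon to the aldehyde carbon of 2, after which loss of N2 and E1cB-type expulsion of the metal-bound oxygen give the stilbene; the aryl bromide is inert to this catalyst, no stereocentre is formed, and any Z isomer is carried on because both isomers converge in step 4.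

**Step 2**
Reactants: 4 1-(benzyloxy)-3-[(E)-2-(4-bromophenyl)ethenyl]benzene; 5 4-(benzyloxy)-3-hydroxybenzaldehyde
Product: 6 4-(benzyloxy)-3-{4-[(E)-2-[3-(benzyloxy)phenyl]ethenyl]phenoxy}benzaldehyde
Conditions: 5 (1.2 equiv), CuI (10 mol%), picolinic acid (20 mol%), K3PO4 (2 equiv), DMSO, 90 °C, 24 h, argon
Reagents that add atoms: none
Why: Ullmann-type copper-catalysed diaryl ether synthesis, in which the picolinate-ligated monovalent copper phenoxide of 5 couples with the unactivated aryl bromide 4 under conditions suited to ortho-substituted phenols, while the non-enolisable aldehyde, the stilbene and the benzyl ethers are untouched.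

**Step 3**
Reactants: 6 4-(benzyloxy)-3-{4-[(E)-2-[3-(benzyloxy)phenyl]ethenyl]phenoxy}benzaldehyde; 7 2,3-bis(benzyloxy)benzaldehyde
Product: 9 1-(benzyloxy)-2-{4-[(E)-2-[3-(benzyloxy)phenyl]ethenyl]phenoxy}-4-[(E)-2-[2,3-bis(benzyloxy)phenyl]ethenyl]benzene, via hydrazone 8 (not isolated)
Conditions: 7 (1.5 equiv), N2H4·H2O (1.55 equiv), THF, rt, 30 min; then 6 (1.0 equiv), [Ru(p-cymene)Cl2]2 (2.5 mol%), Me2PCH2CH2PMe2 (dmpe, 5 mol%), KOt-Bu (50 mol%), THF, 80 °C, 16 h, argon
Reagents that add atoms: hydrazine hydrate, NN.O (its two nitrogens are held in 8 and leave as N2 before 9)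
Why: The same ruthenium-catalysed hydrazone umpolung olefination as in step 1, now with the cheap ring D aldehyde as the carbanion equivalent 8 in excess and the advanced aldehyde 6 as the limiting acceptor; no stereocentre is formed, and E/Z mixtures at either double bond are irrelevant because both are hydrogenated next.

**Step 4**
Reactants: 9 1-(benzyloxy)-2-{4-[(E)-2-[3-(benzyloxy)phenyl]ethenyl]phenoxy}-4-[(E)-2-[2,3-bis(benzyloxy)phenyl]ethenyl]benzene
Product: 10 3-[2-(4-hydroxy-3-{4-[2-(3-hydroxyphenyl)ethyl]phenoxy}phenyl)ethyl]benzene-1,2-diol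
Conditions: H2 (1 atm), 10% Pd/C, EtOAc–MeOH (1:1), rt, 16 h; filtered under argon
Reagents that add atoms: none
Why: Heterogeneous catalytic hydrogenation, in which Pd/C under H2 saturates both stilbene double bonds and hydrogenolyses all four aryl benzyl ethers in one operation, while the diaryl ether and the arene rings are stable at 1 atm and room temperature; the product is achiral, so no stereocentre has to be set.

**Compound list**
1 | 3-(benzyloxy)benzaldehyde | O=Cc1cccc(OCc2ccccc2)c1 | starting material
2 | 4-bromobenzaldehyde | O=Cc1ccc(Br)cc1 | starting material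
3 | [(E)-3-(benzyloxy)benzylidene]hydrazine (N–H hydrazone of 1) | N/N=C/c1cccc(OCc2ccccc2)c1 | intermediate (not isolated)
4 | 1-(benzyloxy)-3-[(E)-2-(4-bromophenyl)ethenyl]benzene | Brc1ccc(/C=C/c2cccc(OCc3ccccc3)c2)cc1 | intermediate
5 | 4-(benzyloxy)-3-hydroxybenzaldehyde | O=Cc1ccc(OCc2ccccc2)c(O)c1 | starting material
6 | 4-(benzyloxy)-3-{4-[(E)-2-[3-(benzyloxy)phenyl]ethenyl]phenoxy}benzaldehyde | O=Cc1ccc(OCc2ccccc2)c(Oc2ccc(/C=C/c3cccc(OCc4ccccc4)c3)cc2)c1 | intermediate
7 | 2,3-bis(benzyloxy)benzaldehyde | O=Cc1cccc(OCc2ccccc2)c1OCc1ccccc1 | starting material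
8 | [(E)-2,3-bis(benzyloxy)benzylidene]hydrazine (N–H hydrazone of 7) | N/N=C/c1cccc(OCc2ccccc2)c1OCc1ccccc1 | intermediate (not isolated)
9 | 1-(benzyloxy)-2-{4-[(E)-2-[3-(benzyloxy)phenyl]ethenyl]phenoxy}-4-[(E)-2-[2,3-bis(benzyloxy)phenyl]ethenyl]benzene | c1ccc(COc2cccc(/C=C/c3ccc(Oc4cc(/C=C/c5cccc(OCc6ccccc6)c5OCc5ccccc5)ccc4OCc4ccccc4)cc3)c2)cc1 | intermediate
10 | 3-[2-(4-hydroxy-3-{4-[2-(3-hydroxyphenyl)ethyl]phenoxy}phenyl)ethyl]benzene-1,2-diol (achiral) | Oc1cccc(CCc2ccc(Oc3cc(CCc4cccc(O)c4O)ccc3O)cc2)c1 | target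

**Step count:** 4 steps in total; longest linear sequence 4 steps.

**Steps most likely to fail, with fallbacks**

Step 1 may stop at the carbinol instead of eliminating, because a 4-bromophenyl carbinol loses its oxygen less readily than an electron-rich one. The fallback sets out from 1 and 2 and comes back at 4. Hydrazone 3 is made as before and added to 2 under the milder addition variant ([Ru(p-cymene)Cl2]2, dmpe, K3PO4 25 mol%, CsF, THF, 45 °C), so that the racemic carbinol 2-[3-(benzyloxy)phenyl]-1-(4-bromophenyl)ethan-1-ol F1 is isolated on purpose. It is then dehydrated in a separate acid-catalysed step (TsOH·H2O cat., toluene, reflux, Dean–Stark) to give 4.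

Step 2 may be slow because phenol 5 is ortho-substituted and mildly electron-poor, and the bromide 4 is unactivated. The fallback sets out from 5 and comes back at 9; it replaces the copper coupling by a nucleophilic aromatic substitution and reverses the order of the two olefinations.
- Phenol 5 and 4-fluorobenzonitrile (K2CO3, DMF, 130 °C) give 4-[2-(benzyloxy)-5-formylphenoxy]benzonitrile F2.
- The free aldehyde of F2 is coupled with hydrazone 8 (made from 7 as in step 3) to give 4-{2-(benzyloxy)-5-[(E)-2-[2,3-bis(benzyloxy)phenyl]ethenyl]phenoxy}benzonitrile F3.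
- Reduction of the nitrile (i-Bu2AlH, toluene, −78 °C, then aqueous HCl) gives 4-{2-(benzyloxy)-5-[(E)-2-[2,3-bis(benzyloxy)phenyl]ethenyl]phenoxy}benzaldehyde F4.
- Coupling of F4 with hydrazone 3 (made from 1 as in step 1) gives 9, and step 4 follows unchanged.

Step 3 is the riskiest, because 6 is a para-alkoxy (poorly electrophilic) aldehyde and 8 is an ortho-substituted hydrazone, so azine formation or Wolff–Kishner reduction of 8 may win. The fallback sets out from 6 and 7 and comes back at 9. It abandons the hydrazone and joins the two aldehyde carbons by ketyl-type reductive cross-coupling on zerovalent titanium (McMurry coupling: TiCl4, Zn, THF, reflux). Aldehyde 7 is used in threefold excess so that 6 is consumed in the cross-coupling, and 9 is purified by chromatography. This fallback makes no new compound (F0).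

**Further compounds**
F1 | step 1 | 2-[3-(benzyloxy)phenyl]-1-(4-bromophenyl)ethan-1-ol (racemic) | OC(Cc1cccc(OCc2ccccc2)c1)c1ccc(Br)cc1
F2 | step 2 | 4-[2-(benzyloxy)-5-formylphenoxy]benzonitrile | N#Cc1ccc(Oc2cc(C=O)ccc2OCc2ccccc2)cc1
F3 | step 2 | 4-{2-(benzyloxy)-5-[(E)-2-[2,3-bis(benzyloxy)phenyl]ethenyl]phenoxy}benzonitrile | N#Cc1ccc(Oc2cc(/C=C/c3cccc(OCc4ccccc4)c3OCc3ccccc3)ccc2OCc2ccccc2)cc1
F4 | step 2 | 4-{2-(benzyloxy)-5-[(E)-2-[2,3-bis(benzyloxy)phenyl]ethenyl]phenoxy}benzaldehyde | O=Cc1ccc(Oc2cc(/C=C/c3cccc(OCc4ccccc4)c3OCc3ccccc3)ccc2OCc2ccccc2)cc1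
F0 | step 3 | none | none
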